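## Structural features

Target 22 is a linear propelargonidin trimer: three flavan-3-ol units (ring A a phloroglucinol-type ring, ring C the dihydropyran, ring B a 4-hydroxyphenyl group on C2) joined top to middle and middle to bottom by C4–C8 bonds. Read from the SMILES, the top and bottom units are (2R,3R) as in (−)-epiafzelechin, the top one with its C4 aryl trans to O3 (4R). The middle unit is (2S,3S,4R), the mirror-image series, again 2,3-cis-3,4-trans. C2, C3 and C4 are therefore contiguous in two of the three rings C, and eight stereocentres must be controlled. The fragile parts are the eleven phenols (oxidation, base), the two interflavan bonds (cleaved by acid through ipso-protonation of ring A) and the benzylic C2–O1 ethers. The real difficulty is the middle unit: it cannot be taken from the natural monomer, its three stereocentres lie between two bulky chiral units, C4 carries two 2,6-dioxygenated aryl groups, and its ring A must be linked at C8 and not at C6. The feature exploited is this: without the O1–C2–C3–C4 chain of the middle unit, its ring A is a phloroglucinol substituted only by C4 of the top unit. Its two CH carbons (future C4a and C6) and the two flanking oxygens (future O1 and O7) are exchanged by rotation about the C4(top)–C8 bond, so C–C bonding at either CH and closure on the adjacent oxygen give the same 8-linked chroman, provided the oxygen para to the top unit (future O5) is capped. Because O3 and ring B of the middle unit lie on the face opposite to the C4 aryl, C4, once set, can direct the other two centres.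

## Logic of the disconnections

22 ⇒ 21. Eleven O–CH2Ph bonds are cut. Reason: free phloroglucinol and phenol rings would not survive oxidants, bases and organometallic reagents, and benzyl is the one group that a single neutral hydrogenolysis removes from every position. Gain: every earlier compound is a non-polar, air-stable ether. Demand: the last step must leave the two C4–C8 bonds and the three benzylic C2–O1 bonds intact, so no acid and no second kind of protecting group is allowed there.

21 ⇒ 17 + 20. The bond between C2 of the middle unit and its ring B is cut, and O3 is traced back to an oxirane oxygen bridging C2 and C3. Reason: ring B and O3 are cis to each other and trans to the C4 aryl, which is the signature of a syn addition of aryl and oxygen to the open face of a C2=C3 bond. Gain: ring B and two stereocentres leave the middle unit. Demand: the aryl group of 20 must reach C2 on the face of the oxirane oxygen, not by backside attack, and it must leave aluminium in preference to the two methyl groups.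

17 ⇒ 16. The C2–O and C3–O bonds of the oxirane are cut. Reason: the enol ether is the most electron-rich π bond and takes oxygen from a neutral oxidant. Gain: C4 is the only stereocentre left in the middle ring C. Demand: oxygen transfer anti to the C4 aryl and conditions mild enough for an acid-labile acetal epoxide.

16 ⇒ 14 ⇒ 13. No skeletal bond is cut; C2=C3 is traced back to the lactol (C2–OH, C3–H) and the O7 benzyl ether to the free phenol. Reason: the lactol is the oxidation level in which the annulation delivers C2, and O7 has to be free during the annulation for symmetry. Gain: the product of the key step is reached. Demand: ring C must stay closed while O7 is alkylated, and the dehydration must not be acidic enough to break a C4–C8 bond. Hence alkylation with a minimum of weak base and elimination through the anomeric sulfonate.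

13 ⇒ 11 + 7. The C4–C4a and O1–C2 bonds of the middle unit are cut. Reason: the dihydroxyphenyl ring of 11 has two CH carbons and two hydroxyls made equivalent by rotation, and its third oxygen is capped, so only the 8-linked chroman can form without any directing or blocking group. Gain: the trimer falls into two pieces of similar size from the same monomer, and only one stereocentre has to be set. Demand: the catalyst must choose the enal face against two remote chiral units, two hindered partners must still react, and 7 must be the limiting component so that the remaining CH/OH pair of 13 is not annulated as well.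

7 ⇒ 4 ⇒ 3. The C8–Cβ bond between ring A of the bottom unit and the propenal chain is cut to a C8–Br bond, and this to C8–H. Reason: C8 is the more nucleophilic ring carbon of a 5,7-dialkoxyflavan, and halogen–metal exchange turns the marked position into a carbon nucleophile. Gain: the bottom unit is the protected natural monomer, and the enal is reached from 4 in one step instead of an aldehyde/olefination pair. Demand: C8 over C6 selectivity and E geometry.

11 ⇒ 10 ⇒ 8 + 9. The O–benzyl bond para to the flavanyl group is cut, then the C4–aryl bond. Reason: 9 has three equivalent CH carbons, so its arylation has no regiochemistry, whereas a nucleophile already carrying the benzyl group would offer two kinds of carbon. The C4 cation of the 2,3-cis series is attacked trans to O3. Gain: the top unit is again the protected monomer plus a commodity phenol. Demand: mono-arylation (excess of 9), 4β selectivity, and alkylation of the one unhindered hydroxyl of 10 only.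

8 ⇒ 3 ⇒ 1. The C4–O bond is cut to C4–H and four O–benzyl bonds to the free hydroxyls. Reason: benzylic oxidation next to the electron-rich ring A is the standard way to make C4 electrophilic. Gain: 3 serves both halves, so 1 is the only chiral starting material. Demand: oxidation at C4 and not at C2, and no C2 epimerisation during protection.

20 ⇒ 18. The aryl–Al bond is cut to C–Br through 19. Reason: ring B must arrive as a nucleophile on a Lewis-acidic metal, and with two methyl groups as spectator ligands each aluminium carries exactly one ring-B group, so none is wasted. Gain: a commercial bromide and a commercial chloroalane. Demand: complete transmetalation, so that no free 19 opens 17 from the back.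

## Other disconnections considered

Alternative 1: The cut is C3–C4 and O1–C2 of the middle ring C, a [4+2] disconnection. In the forward sense a bulky chiral BINOL-derived phosphoric acid would dehydrate the o-hydroxybenzhydrol A2 to its ortho-quinone methide (C4=C4a–C8a=O1), and the (Z)-styrylboronate A3 would add as the 2π partner to give the C3 boronate A1. Oxidation of the C–B bond with retention would give 21.
- In its favour: all three stereocentres of the middle ring would be made in one step, the Z geometry maps onto the 2,3-cis relation, and the polarity of both partners fixes the orientation (nucleophilic alkene carbon to C4).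
- Against it here: A2 needs a ring A whose C4a is already carbon-substituted and in which one particular phenol is free; this is the regiochemical problem that the chosen plan avoids by symmetry. The quinone methide carbon would carry a 2,4,6-trioxygenated aryl group, which stabilises and crowds it, and the boronate is not an electron-rich alkene. A stepwise cationic addition is therefore likely, and bond rotation in it would erode the cis relation. The acid that ionises A2 also threatens the C4–C8 bond of the top unit and retro-Friedel–Crafts cleavage of A2 itself.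
- Comparison: on structure the alternative is the better plan for stereocentres per step (three against one) and the equal of the chosen plan in having no ring-closure regiochemistry in the key step. On mechanism it asks for orientation, endo/exo and facial selectivity at once on a sluggish cation, against a single facial choice in the chosen plan. On step economy it is better after the key step (two steps against five) but pays for this before it, so the totals should be similar.

Alternative 2: The cut is O1–C2 and C4–C8 of the lower junction. Anodic oxidation of the diarylcyclopropane A5 would give a radical cation; the ring-A phenol would open it at C2 with inversion (closing ring C), further oxidation would give the C4 cation, and C8 of 3 would add trans to the pivaloate to give A4. Ester cleavage would then give 21.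
- In its favour: the lower interflavan bond would be made as in classical proanthocyanidin couplings (C4 cation plus C8 of an intact monomer), so for that bond the alternative is closer to precedent than the chosen plan and needs no C8 functionalisation of the bottom unit. Acyloxy participation is a well-founded control for 3,4-trans addition, and C2 and C3 are relayed stereospecifically from the three-membered ring.
- Against it here: the electrolysis would be run on a molecule, and with a nucleophile, whose trialkoxyarene rings should oxidise at potentials at or below that of the arylcyclopropane, and the product is richer still. C6 of 3 can compete with C8. A5 is an enantiopure 1,2,3-trisubstituted cyclopropane on a hindered, desymmetrised ring A and would itself need a long synthesis.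
- Comparison: on structure it forms two bonds and defines three centres in one step (better than the chosen plan). On mechanism, radical-cation chemistry in a polyphenol ether is the least predictable of the four plans. On step economy it is better after the key step (two steps) and better for the bottom unit, but clearly worse for the precursor.

Alternative 3: The cut is C4–C4a and C4–C8 of the lower junction, both at the aldehyde carbon. A boron Lewis acid would make the aldehyde carbon of A7 attack C4a (closing ring C), the resulting benzylic hydroxyl would ionise, and C8 of 3 would add to the cation to give the fully benzylated trimer A6, one hydrogenolysis from 22.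
- In its favour: it has the shortest endgame of all (one step after the key step against five: the better plan on this point) and makes two C–C bonds in one flask. Ring closure has no regiochemistry because C4a is the only free carbon ortho to O1, which makes it the equal of the chosen plan there. Capture of a 2,3-cis flavanyl cation trans to O3 is well founded.
- Against it here: A7 is a β-aryloxy-α-benzyloxy aldehyde, epimerisable at C3 and prone to β-elimination of the aryloxide even while it is being made. Its O1–C2 ether must be formed at one specific, hindered hydroxyl of a desymmetrised ring A with control of C2, and C2/C3 of the unnatural series must come from a separate asymmetric synthesis. The Lewis-acid step exposes the existing C4–C8 bond to the conditions known to cleave and scramble such bonds, and C6 of 3 or a second cyclised molecule can capture the cation.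
- Comparison: on structure and step economy after the key step it is the better plan. On mechanism the chosen plan is safer, because its key step runs close to neutrality with a reagent-controlled stereocentre, and the chosen precursor 11 is far easier to reach than A7.

Key step: step 7

Remark: on the steric model of the (E)-s-trans iminium ion the (R)-amine gives the C4 configuration of 22, and this is assumed. Compounds 1, 9, 18, 3-(dimethylamino)acrolein, Me2AlCl (hexane solution) and the (R)-amine are taken as purchasable, and dimethyldioxirane as a freshly prepared acetone solution.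

## Steps

Step 1
Reactants: 1 (−)-epiafzelechin [(2R,3R)-2-(4-hydroxyphenyl)chroman-3,5,7-triol]
Product: 3 (2R,3R)-3,5,7,4'-tetra-O-benzylepiafzelechin, via 5,7,4'-tri-O-benzylepiafzelechin 2 (not isolated)
Conditions: BnBr (3.3 equiv), K2CO3, DMF, 0 °C → rt; then NaH (1.5 equiv), BnBr (1.5 equiv), Bu4NI (cat.), 0 °C → rt
Reagents that add atoms: benzyl bromide, BrCc1ccccc1
Why: Williamson ether synthesis in two stages in one flask: the carbonate alkylates only the three phenols and NaH then converts the secondary 3-OH into its alkoxide for the fourth benzylation; no bond to C2 or C3 is touched, and capping the phenols before the strong base is added removes the phenoxide-driven C2 epimerisation and limits C-benzylation.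

Step 2
Reactants: 3 (2R,3R)-3,5,7,4'-tetra-O-benzylepiafzelechin
Product: 4 8-bromo-3,5,7,4'-tetra-O-benzylepiafzelechin
Conditions: NBS (1.0 equiv), CH2Cl2, −78 → 0 °C
Reagents that add atoms: N-bromosuccinimide, O=C1CCC(=O)N1Br
Why: Electrophilic aromatic bromination; C8 is the more nucleophilic ring-A carbon of 5,7-dialkoxyflavans, and one equivalent at low temperature should give the 8-bromide as in the benzylated catechin series, ring B and the benzyl groups being far less activated.

Step 3
Reactants: 4 8-bromo-3,5,7,4'-tetra-O-benzylepiafzelechin
Product: 7 (E)-3-(3,5,7,4'-tetra-O-benzylepiafzelechin-8-yl)propenal, via 8-lithio-tetra-O-benzylepiafzelechin 5 (not isolated), via lithium aminoallyl alkoxide 6 (not isolated)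
Conditions: n-BuLi (1.1 equiv), THF, −78 °C; (E)-3-(dimethylamino)acrolein (1.5 equiv), −78 → 0 °C; 1 M HCl, THF, 0 °C
Reagents that add atoms: 3-(dimethylamino)acrolein, CN(C)/C=C/C=O
Why: Bromine–lithium exchange, 1,2-addition of the aryllithium to the vinylogous formamide and acid-induced loss of dimethylamine (vinylogous formylation) give the enal in one operation; the conjugated E isomer is the thermodynamic product of the elimination, and the benzyl ethers and C2/C3 are inert at −78 °C.

Step 4
Reactants: 3 (2R,3R)-3,5,7,4'-tetra-O-benzylepiafzelechin
Product: 8 4β-(2-ethoxyethoxy)-3,5,7,4'-tetra-O-benzylepiafzelechin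
Conditions: DDQ (2 equiv), 2-ethoxyethanol (5 equiv), CH2Cl2, rt
Reagents that add atoms: 2-ethoxyethanol, CCOCCO
Why: Benzylic oxidation by hydride abstraction: DDQ removes H4, which is activated by the ring-A oxygens ortho and para to C4a, and the alcohol traps the cation trans to the 3-benzyloxy group; this activation is standard for benzylated flavan-3-ols, and the C4 configuration is of no consequence because C4 is ionised again in step 5.

Step 5
Reactants: 8 4β-(2-ethoxyethoxy)-3,5,7,4'-tetra-O-benzylepiafzelechin; 9 phloroglucinol (5 equiv)
Product: 10 4β-(2,4,6-trihydroxyphenyl)-3,5,7,4'-tetra-O-benzylepiafzelechin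
Conditions: BF3·OEt2 (1.0 equiv), THF–CH2Cl2, −40 → 0 °C
Reagents that add atoms: none
Why: Lewis-acid ionisation of the C4 ether and Friedel–Crafts arylation of the benzylic cation; 9 has three equivalent CH positions, its excess suppresses a second alkylation and is washed out with water, and the arene adds anti to the 3-benzyloxy group of the 2,3-cis cation, which sets C4 of the top unit as 4β (3,4-trans) as is usual in the epi series.

Step 6
Reactants: 10 4β-(2,4,6-trihydroxyphenyl)-3,5,7,4'-tetra-O-benzylepiafzelechin
Product: 11 4β-(4-benzyloxy-2,6-dihydroxyphenyl)-3,5,7,4'-tetra-O-benzylepiafzelechin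
Conditions: BnBr (1.0 equiv), K2CO3 (1.05 equiv), DMF, −10 °C → rt
Reagents that add atoms: benzyl bromide, BrCc1ccccc1
Why: Williamson etherification under stoichiometric control: the hydroxyl para to the flavanyl group is the only one with two free ortho positions and no hydrogen bond to the oxygens of the top unit, so its phenoxide should form and react first; unreacted 10 and over-alkylated material would be removed by chromatography.

Step 7
Reactants: 11 4β-(4-benzyloxy-2,6-dihydroxyphenyl)-3,5,7,4'-tetra-O-benzylepiafzelechin (1.3 equiv); 7 (E)-3-(3,5,7,4'-tetra-O-benzylepiafzelechin-8-yl)propenal (1.0 equiv)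
Product: 13 nona-O-benzyl trimer lactol (middle unit: 5-benzyloxy-7-hydroxy-4-arylchroman-2-ol bonded at C8 to C4 of the top unit and at C4 to C8 of the bottom unit; both anomers; C4 as in 22), via open-chain 3,3-diarylpropanal 12 (not isolated)
Conditions: (R)-2-[diphenyl(trimethylsilyloxy)methyl]pyrrolidine (20 mol %), PhCO2H (20 mol %), CH2Cl2, 0 °C → rt
Reagents that add atoms: none
Why: The amine condenses with 7 to the (E)-s-trans iminium ion; the dihydroxyphenyl ring of 11 adds through one of its two CH carbons (ortho to one hydroxyl, para to the other) to the β-carbon in a Friedel–Crafts step, rearomatises, and the enamine is protonated and hydrolysed to aldehyde 12 with release of the amine. The phenol next to the new bond then adds to the aldehyde carbon in a 6-exo-trig hemiacetalisation that closes ring C (O1–C2) and gives 13 as both anomers. The closest known reaction type is the diarylprolinol silyl ether-catalysed Friedel–Crafts alkylation/hemiacetalisation of naphthols, sesamol and 3,5-dialkoxyphenols with enals to 4-substituted chroman-2-ols. C4 is the only new defined stereocentre and is set by the catalyst: the CPh2(OSiMe3) group of the (R)-amine covers one face of the iminium ion and the arene approaches the other, which gives the C4 configuration of 22 (the (S)-amine would give the epimer); the stereocentres of both partners are several bonds from the reacting carbons and should not override this. No regioselectivity is needed at the nucleophile, because rotation about the C4–aryl bond exchanges its two CH positions and its two hydroxyls and the third oxygen is benzylated, so only the 8-linked chroman can form. C- over O-alkylation follows from the reversibility of the oxa-Michael addition, and the benzylated rings A elsewhere are far weaker nucleophiles than the free dihydroxyphenyl ring. A second annulation at the remaining CH/OH pair (C6/O7) is held back by using 7 as the limiting partner and by the extra crowding in 13.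

Step 8
Reactants: 13 nona-O-benzyl trimer lactol
Product: 14 deca-O-benzyl trimer lactol (as 13 with O7 of the middle unit benzylated; both anomers)
Conditions: BnBr (1.2 equiv), K2CO3 (1.2 equiv), DMF, 0 °C → rt
Reagents that add atoms: benzyl bromide, BrCc1ccccc1
Why: Williamson etherification of the one remaining phenol; with little more than one equivalent of weak base only the phenol and not the lactol hydroxyl is deprotonated, so ring C should stay closed, and the oxygen that ring opening would expose (O1) lies between two branched benzylic substituents and should alkylate far more slowly than O7.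

Step 9
Reactants: 14 deca-O-benzyl trimer lactol
Product: 16 deca-O-benzyl trimer 4H-chromene (middle ring C: O1–C2=C3–C4; C4 unchanged), via anomeric mesylate 15 (not isolated)
Conditions: MsCl (3 equiv), Et3N (8 equiv), CH2Cl2, 0 → 40 °C
Reagents that add atoms: none
Why: Dehydration of a lactol to the cyclic enol ether through its anomeric sulfonate, a known route to glycals and 4H-chromenes: the mesylate ionises to the O1-stabilised oxocarbenium ion and Et3N removes H3; the medium stays basic, which spares the C4–C8 bond, and H4 is not acidic enough to be touched, so C4 keeps its configuration.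

Step 10
Reactants: 16 deca-O-benzyl trimer 4H-chromene
Product: 17 deca-O-benzyl trimer 2,3-epoxychroman (oxirane oxygen on the face opposite to the C4 aryl of the middle unit)
Conditions: DMDO (1.2 equiv, acetone), CH2Cl2, −40 → 0 °C; evaporation below 0 °C, used at once
Reagents that add atoms: dimethyldioxirane, CC1(C)OO1
Why: Epoxidation of an electron-rich enol ether by dimethyldioxirane, as for glycals (neutral, acetone the only by-product); the oxygen is delivered anti to the pseudo-axial C4 aryl group, which sets C3 of the middle unit, and the labile epoxide is not purified.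

Step 11
Reactants: 18 1-(benzyloxy)-4-bromobenzene
Product: 20 (4-benzyloxyphenyl)dimethylaluminium (ether–hexane solution, decanted from LiCl), via 4-benzyloxyphenyllithium 19 (not isolated)
Conditions: n-BuLi (1.0 equiv), Et2O–THF (4:1), −78 °C; Me2AlCl (1.0 equiv, hexanes), −78 °C → rt
Reagents that add atoms: dimethylaluminium chloride, C[Al](C)Cl
Why: Bromine–lithium exchange followed by salt metathesis of the aryllithium with one equivalent of Me2AlCl, the usual preparation of aryl(dimethyl)alanes; the benzyl ether is inert at −78 °C, LiCl settles from the ether–hexane mixture, and each aluminium then carries one ring-B aryl group beside two methyl spectator ligands.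

Step 12
Reactants: 17 deca-O-benzyl trimer 2,3-epoxychroman; 20 (4-benzyloxyphenyl)dimethylaluminium (2.5 equiv)
Product: 21 undeca-O-benzyl trimer with free 3-OH in the middle unit (middle unit 2,3-cis-3,4-trans as in 22)
Conditions: Et2O–CH2Cl2, −78 → 0 °C; aq. KNaC4H4O6
Reagents that add atoms: none
Why: Proposed new method: the alane should bind the oxirane oxygen of 17 as a Lewis acid, the C2–O bond should ionise to the O1-stabilised oxocarbenium ion held as a tight ion pair with the aluminate on O3, and the aryl group, which as an sp2 ligand leaves an aryl(dimethyl)aluminate far more readily than methyl, should pass from aluminium to C2 on the face the aluminate occupies, i.e. syn to O3 and anti to the C4 aryl, which sets C2 and gives the 2,3-cis-3,4-trans ring; the closest known reaction type is the syn opening of glycal epoxides (1,2-anhydro sugars) by triaryl- and trialkylalanes to 1,2-cis C-glycosides, from which this step differs in that the ring oxygen is an aryl ether oxygen, the cation is less stabilised and the alane is a mixed one.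

Step 13
Reactants: 21 undeca-O-benzyl trimer
Product: 22 epiafzelechin-(4β→8)-ent-epiafzelechin-(4α→8)-epiafzelechin (target)
Conditions: H2 (1 atm), Pd(OH)2/C, THF–MeOH–H2O (degassed), rt
Reagents that add atoms: none
Why: Hydrogenolysis of the eleven benzyl ethers over Pd(OH)2/C, the standard last step for benzylated proanthocyanidins; the interflavan links are C–C bonds and the C2–O1 ethers of flavans are known to survive these conditions, so no stereocentre is touched.

## Compound list

1 | (−)-epiafzelechin, (2R,3R)-2-(4-hydroxyphenyl)chroman-3,5,7-triol | Oc1cc(O)c2c(c1)O[C@H](c1ccc(O)cc1)[C@H](O)C2 | starting material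
2 | 5,7,4'-tri-O-benzylepiafzelechin (3-OH free) | C(c3ccccc3)Oc1cc(OCc3ccccc3)c2c(c1)O[C@H](c1ccc(OCc3ccccc3)cc1)[C@H](O)C2 | intermediate
3 | (2R,3R)-3,5,7,4'-tetra-O-benzylepiafzelechin | C(c3ccccc3)Oc1cc(OCc3ccccc3)c2c(c1)O[C@H](c1ccc(OCc3ccccc3)cc1)[C@H](OCc3ccccc3)C2 | intermediate
4 | 8-bromo-3,5,7,4'-tetra-O-benzylepiafzelechin | Brc6c(OCc5ccccc5)cc(OCc5ccccc5)c7c6O[C@H](c8ccc(OCc5ccccc5)cc8)[C@H](OCc5ccccc5)C7 | intermediate
5 | 8-lithio-3,5,7,4'-tetra-O-benzylepiafzelechin | [Li]c6c(OCc5ccccc5)cc(OCc5ccccc5)c7c6O[C@H](c8ccc(OCc5ccccc5)cc8)[C@H](OCc5ccccc5)C7 | intermediate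
6 | lithium (E)-3-(dimethylamino)-1-(3,5,7,4'-tetra-O-benzylepiafzelechin-8-yl)prop-2-en-1-olate (both C1 epimers) | [Li+].[O-]C(/C=C/N(C)C)c6c(OCc5ccccc5)cc(OCc5ccccc5)c7c6O[C@H](c8ccc(OCc5ccccc5)cc8)[C@H](OCc5ccccc5)C7 | intermediate
7 | (E)-3-(3,5,7,4'-tetra-O-benzylepiafzelechin-8-yl)propenal | O=C/C=C/c6c(OCc5ccccc5)cc(OCc5ccccc5)c7c6O[C@H](c8ccc(OCc5ccccc5)cc8)[C@H](OCc5ccccc5)C7 | intermediate
8 | 4β-(2-ethoxyethoxy)-3,5,7,4'-tetra-O-benzylepiafzelechin (C4–O trans to 3-OBn) | C(c5ccccc5)Oc1ccc([C@H]2Oc3cc(OCc5ccccc5)cc(OCc5ccccc5)c3[C@H](OCCOCC)[C@H]2OCc5ccccc5)cc1 | intermediate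
9 | phloroglucinol | Oc1cc(O)cc(O)c1 | starting material
10 | 4β-(2,4,6-trihydroxyphenyl)-3,5,7,4'-tetra-O-benzylepiafzelechin | C(c5ccccc5)Oc1ccc([C@H]2Oc3cc(OCc5ccccc5)cc(OCc5ccccc5)c3[C@H](c3c(O)cc(O)cc3O)[C@H]2OCc5ccccc5)cc1 | intermediate
11 | 4β-(4-benzyloxy-2,6-dihydroxyphenyl)-3,5,7,4'-tetra-O-benzylepiafzelechin | C(c5ccccc5)Oc1ccc([C@H]2Oc3cc(OCc5ccccc5)cc(OCc5ccccc5)c3[C@H](c3c(O)cc(OCc5ccccc5)cc3O)[C@H]2OCc5ccccc5)cc1 | intermediate
12 | open-chain aldehyde: 3-[6-benzyloxy-2,4-dihydroxy-3-(top unit-4β-yl)phenyl]-3-(bottom unit-8-yl)propanal, C3 of the propanal as C4 of 22 | C(c5ccccc5)Oc1ccc([C@H]2Oc3cc(OCc5ccccc5)cc(OCc5ccccc5)c3[C@H](c3c(O)cc(OCc5ccccc5)c([C@H](CC=O)c6c(OCc5ccccc5)cc(OCc5ccccc5)c7c6O[C@H](c8ccc(OCc5ccccc5)cc8)[C@H](OCc5ccccc5)C7)c3O)[C@H]2OCc5ccccc5)cc1 | intermediate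
13 | nona-O-benzyl trimer lactol: middle unit 5-benzyloxy-7-hydroxy-4-arylchroman-2-ol, both anomers, C4 as in 22 | C(c5ccccc5)Oc1ccc([C@H]2Oc3cc(OCc5ccccc5)cc(OCc5ccccc5)c3[C@H](c3c(O)cc(OCc5ccccc5)c4c3OC(O)C[C@@H]4c6c(OCc5ccccc5)cc(OCc5ccccc5)c7c6O[C@H](c8ccc(OCc5ccccc5)cc8)[C@H](OCc5ccccc5)C7)[C@H]2OCc5ccccc5)cc1 | intermediate
14 | deca-O-benzyl trimer lactol: as 13 with 7-OBn in the middle unit | C(c5ccccc5)Oc1ccc([C@H]2Oc3cc(OCc5ccccc5)cc(OCc5ccccc5)c3[C@H](c3c(OCc5ccccc5)cc(OCc5ccccc5)c4c3OC(O)C[C@@H]4c6c(OCc5ccccc5)cc(OCc5ccccc5)c7c6O[C@H](c8ccc(OCc5ccccc5)cc8)[C@H](OCc5ccccc5)C7)[C@H]2OCc5ccccc5)cc1 | intermediate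
15 | anomeric methanesulfonate of 14 (both anomers) | C(c5ccccc5)Oc1ccc([C@H]2Oc3cc(OCc5ccccc5)cc(OCc5ccccc5)c3[C@H](c3c(OCc5ccccc5)cc(OCc5ccccc5)c4c3OC(OS(C)(=O)=O)C[C@@H]4c6c(OCc5ccccc5)cc(OCc5ccccc5)c7c6O[C@H](c8ccc(OCc5ccccc5)cc8)[C@H](OCc5ccccc5)C7)[C@H]2OCc5ccccc5)cc1 | intermediate
16 | deca-O-benzyl trimer 4H-chromene: middle ring C with C2=C3 | C(c5ccccc5)Oc1ccc([C@H]2Oc3cc(OCc5ccccc5)cc(OCc5ccccc5)c3[C@H](c3c(OCc5ccccc5)cc(OCc5ccccc5)c4c3OC=C[C@@H]4c6c(OCc5ccccc5)cc(OCc5ccccc5)c7c6O[C@H](c8ccc(OCc5ccccc5)cc8)[C@H](OCc5ccccc5)C7)[C@H]2OCc5ccccc5)cc1 | intermediate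
17 | deca-O-benzyl trimer 2,3-epoxychroman: oxirane anti to the C4 aryl of the middle unit | C(c5ccccc5)Oc1ccc([C@H]2Oc3cc(OCc5ccccc5)cc(OCc5ccccc5)c3[C@H](c3c(OCc5ccccc5)cc(OCc5ccccc5)c4c3O[C@H]9O[C@H]9[C@@H]4c6c(OCc5ccccc5)cc(OCc5ccccc5)c7c6O[C@H](c8ccc(OCc5ccccc5)cc8)[C@H](OCc5ccccc5)C7)[C@H]2OCc5ccccc5)cc1 | intermediate
18 | 1-(benzyloxy)-4-bromobenzene | Brc1ccc(OCc2ccccc2)cc1 | starting material
19 | 4-benzyloxyphenyllithium | [Li]c1ccc(OCc2ccccc2)cc1 | intermediate
20 | (4-benzyloxyphenyl)dimethylaluminium | C[Al](C)c1ccc(OCc2ccccc2)cc1 | intermediate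
21 | undeca-O-benzyl trimer, middle 3-OH free, middle unit 2,3-cis-3,4-trans | C(c5ccccc5)Oc1ccc([C@H]2Oc3cc(OCc5ccccc5)cc(OCc5ccccc5)c3[C@H](c3c(OCc5ccccc5)cc(OCc5ccccc5)c4c3O[C@@H](c9ccc(OCc5ccccc5)cc9)[C@@H](O)[C@@H]4c6c(OCc5ccccc5)cc(OCc5ccccc5)c7c6O[C@H](c8ccc(OCc5ccccc5)cc8)[C@H](OCc5ccccc5)C7)[C@H]2OCc5ccccc5)cc1 | intermediate
22 | epiafzelechin-(4β→8)-ent-epiafzelechin-(4α→8)-epiafzelechin; top (2R,3R,4R), middle (2S,3S,4R), bottom (2R,3R) | Oc1ccc([C@H]2Oc3cc(O)cc(O)c3[C@H](c3c(O)cc(O)c4c3O[C@@H](c3ccc(O)cc3)[C@@H](O)[C@@H]4c3c(O)cc(O)c4c3O[C@H](c3ccc(O)cc3)[C@H](O)C4)[C@H]2O)cc1 | target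

## Step count and least certain steps

Total step count: 13. Longest linear sequence: 10 steps (steps 1, 4, 5, 6, 7, 8, 9, 10, 12, 13).

Step 12 (labelled step). What is most likely to go wrong is loss of the syn aryl transfer. After ionisation of the epoxide, a hydride shift from C3 (to the chroman-3-one) or capture of the C2 cation by a benzylated phloroglucinol ring may outrun aryl transfer, because an aryloxy-stabilised cation is more electrophilic than the alkoxy-stabilised cation of glycals. A methyl group may be transferred in place of the aryl group. Backside attack by a second alane molecule would give the 2,3-trans ring, and the epoxide may decompose before it meets the reagent (which also bears on step 10).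

Step 7 (key step). What is most likely to go wrong is poor conversion. The iminium ion of 7 carries a 2,4,6-trioxygenated aryl group that donates into the acceptor and flanks the β-carbon on both sides, and the nucleophile is hindered by the top unit. Slow turnover would also give time for retro-Friedel–Crafts equilibration (loss of facial selectivity) and for a second annulation.

The fallback sets out from 4 (through 5) and 11 and comes back at 13. It replaces the enal by a much stronger acceptor. Quenching 5 with N,N-dimethylformamide would give the 8-carbaldehyde F1. Knoevenagel condensation with 2,2-dimethyl-1,3-dioxane-4,6-dione (piperidinium acetate) would give the arylidene derivative F2. F2 and 11 in pyridine at 60 °C would undergo conjugate addition of the phenol ring and lactonisation with loss of acetone and carbon dioxide to the 4-aryl-3,4-dihydrocoumarin F3. Reduction with i-Bu2AlH in toluene at −78 °C would give lactol 13. Catalyst control of C4 is given up in this variant: both C4 epimers of F3 (diastereomers) would form and would have to be separated.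

Step 6. What is most likely to go wrong is loss of site selectivity: benzylation at a hydroxyl ortho to the flavanyl group, double benzylation, or C-benzylation of the phloroglucinol ring, since the three phenols differ only in hindrance and hydrogen bonding.

The fallback sets out from 10 and comes back at 14. It uses a reagent that is far more sensitive to hindrance. i-Pr3SiCl and imidazole in DMF would silylate only the para hydroxyl to give the silyl ether F4. The annulation of step 7 with 7 would give the 5-silyloxy lactol F5. Bu4NF (1 equiv) followed by BnBr and K2CO3 in DMF would exchange silicon for benzyl and benzylate O7 in the same flask to give 14.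

Step 8. What is most likely to go wrong is base-induced ring–chain tautomerism of the lactol during the alkylation, so that the hydroxy aldehyde is benzylated at O1 or consumed by aldol condensation.

The fallback sets out from 13 and comes back at 16. It masks the lactol first. Methanol and trimethyl orthoformate with catalytic pyridinium p-toluenesulfonate at rt would give the methyl acetal F6, which cannot open in base. BnBr and K2CO3 in DMF would give its 7-O-benzyl ether F7. Me3SiOTf with i-Pr2NEt in CH2Cl2 would eliminate methanol to the 4H-chromene 16, which also replaces step 9.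

## Further compounds

F1 | step 7 | 3,5,7,4'-tetra-O-benzylepiafzelechin-8-carbaldehyde | O=Cc6c(OCc5ccccc5)cc(OCc5ccccc5)c7c6O[C@H](c8ccc(OCc5ccccc5)cc8)[C@H](OCc5ccccc5)C7
F2 | step 7 | 5-[(3,5,7,4'-tetra-O-benzylepiafzelechin-8-yl)methylidene]-2,2-dimethyl-1,3-dioxane-4,6-dione | CC1(C)OC(=O)C(=Cc6c(OCc5ccccc5)cc(OCc5ccccc5)c7c6O[C@H](c8ccc(OCc5ccccc5)cc8)[C@H](OCc5ccccc5)C7)C(=O)O1
F3 | step 7 | nona-O-benzyl trimer 3,4-dihydrocoumarin (lactone of 13; wanted C4 epimer shown) | C(c5ccccc5)Oc1ccc([C@H]2Oc3cc(OCc5ccccc5)cc(OCc5ccccc5)c3[C@H](c3c(O)cc(OCc5ccccc5)c4c3OC(=O)C[C@@H]4c6c(OCc5ccccc5)cc(OCc5ccccc5)c7c6O[C@H](c8ccc(OCc5ccccc5)cc8)[C@H](OCc5ccccc5)C7)[C@H]2OCc5ccccc5)cc1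
F4 | step 6 | 4β-[2,6-dihydroxy-4-(triisopropylsilyloxy)phenyl]-3,5,7,4'-tetra-O-benzylepiafzelechin | C(c5ccccc5)Oc1ccc([C@H]2Oc3cc(OCc5ccccc5)cc(OCc5ccccc5)c3[C@H](c3c(O)cc(O[Si](C(C)C)(C(C)C)C(C)C)cc3O)[C@H]2OCc5ccccc5)cc1
F5 | step 6 | trimer lactol as 13 with a triisopropylsilyl ether in place of the 5-benzyl ether of the middle unit | C(c5ccccc5)Oc1ccc([C@H]2Oc3cc(OCc5ccccc5)cc(OCc5ccccc5)c3[C@H](c3c(O)cc(O[Si](C(C)C)(C(C)C)C(C)C)c4c3OC(O)C[C@@H]4c6c(OCc5ccccc5)cc(OCc5ccccc5)c7c6O[C@H](c8ccc(OCc5ccccc5)cc8)[C@H](OCc5ccccc5)C7)[C@H]2OCc5ccccc5)cc1
F6 | step 8 | methyl acetal of 13 (2-methoxychroman, 7-OH free, both anomers) | C(c5ccccc5)Oc1ccc([C@H]2Oc3cc(OCc5ccccc5)cc(OCc5ccccc5)c3[C@H](c3c(O)cc(OCc5ccccc5)c4c3OC(OC)C[C@@H]4c6c(OCc5ccccc5)cc(OCc5ccccc5)c7c6O[C@H](c8ccc(OCc5ccccc5)cc8)[C@H](OCc5ccccc5)C7)[C@H]2OCc5ccccc5)cc1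
F7 | step 8 | methyl acetal of 14 (2-methoxychroman, 7-OBn, both anomers) | C(c5ccccc5)Oc1ccc([C@H]2Oc3cc(OCc5ccccc5)cc(OCc5ccccc5)c3[C@H](c3c(OCc5ccccc5)cc(OCc5ccccc5)c4c3OC(OC)C[C@@H]4c6c(OCc5ccccc5)cc(OCc5ccccc5)c7c6O[C@H](c8ccc(OCc5ccccc5)cc8)[C@H](OCc5ccccc5)C7)[C@H]2OCc5ccccc5)cc1
A1 | alternative 1 | undeca-O-benzyl trimer with a pinacol boronate at C3 of the middle unit | C(c5ccccc5)Oc1ccc([C@H]2Oc3cc(OCc5ccccc5)cc(OCc5ccccc5)c3[C@H](c3c(OCc5ccccc5)cc(OCc5ccccc5)c4c3O[C@@H](c9ccc(OCc5ccccc5)cc9)[C@@H](B9OC(C)(C)C(C)(C)O9)[C@@H]4c6c(OCc5ccccc5)cc(OCc5ccccc5)c7c6O[C@H](c8ccc(OCc5ccccc5)cc8)[C@H](OCc5ccccc5)C7)[C@H]2OCc5ccccc5)cc1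
A2 | alternative 1 | o-hydroxybenzhydrol: (bottom unit-8-yl)[4,6-dibenzyloxy-2-hydroxy-3-(top unit-4β-yl)phenyl]methanol (both carbinol epimers) | C(c5ccccc5)Oc1ccc([C@H]2Oc3cc(OCc5ccccc5)cc(OCc5ccccc5)c3[C@H](c3c(OCc5ccccc5)cc(OCc5ccccc5)c(C(O)c6c(OCc5ccccc5)cc(OCc5ccccc5)c7c6O[C@H](c8ccc(OCc5ccccc5)cc8)[C@H](OCc5ccccc5)C7)c3O)[C@H]2OCc5ccccc5)cc1
A3 | alternative 1 | (Z)-2-[2-(4-benzyloxyphenyl)ethenyl]-4,4,5,5-tetramethyl-1,3,2-dioxaborolane | CC1(C)OB(/C=C\c2ccc(OCc3ccccc3)cc2)OC1(C)C
A4 | alternative 2 | undeca-O-benzyl trimer with a pivaloate on O3 of the middle unit | C(c5ccccc5)Oc1ccc([C@H]2Oc3cc(OCc5ccccc5)cc(OCc5ccccc5)c3[C@H](c3c(OCc5ccccc5)cc(OCc5ccccc5)c4c3O[C@@H](c9ccc(OCc5ccccc5)cc9)[C@@H](OC(=O)C(C)(C)C)[C@@H]4c6c(OCc5ccccc5)cc(OCc5ccccc5)c7c6O[C@H](c8ccc(OCc5ccccc5)cc8)[C@H](OCc5ccccc5)C7)[C@H]2OCc5ccccc5)cc1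
A5 | alternative 2 | diarylcyclopropane: 2-(4-benzyloxyphenyl)-3-[4,6-dibenzyloxy-2-hydroxy-3-(top unit-4β-yl)phenyl]cyclopropyl pivaloate (aryl groups trans, pivaloate trans to the 4-benzyloxyphenyl group) | C(c5ccccc5)Oc1ccc([C@H]2Oc3cc(OCc5ccccc5)cc(OCc5ccccc5)c3[C@H](c3c(OCc5ccccc5)cc(OCc5ccccc5)c([C@@H]9[C@H](OC(=O)C(C)(C)C)[C@H]9c8ccc(OCc5ccccc5)cc8)c3O)[C@H]2OCc5ccccc5)cc1
A6 | alternative 3 | dodeca-O-benzyl trimer (fully benzylated 22) | C(c5ccccc5)Oc1ccc([C@H]2Oc3cc(OCc5ccccc5)cc(OCc5ccccc5)c3[C@H](c3c(OCc5ccccc5)cc(OCc5ccccc5)c4c3O[C@@H](c9ccc(OCc5ccccc5)cc9)[C@@H](OCc5ccccc5)[C@@H]4c6c(OCc5ccccc5)cc(OCc5ccccc5)c7c6O[C@H](c8ccc(OCc5ccccc5)cc8)[C@H](OCc5ccccc5)C7)[C@H]2OCc5ccccc5)cc1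
A7 | alternative 3 | aryl ether aldehyde: 2-benzyloxy-3-(4-benzyloxyphenyl)-3-[3,5-dibenzyloxy-2-(top unit-4β-yl)phenoxy]propanal (C2 and C3 of the future middle unit as in 22) | C(c5ccccc5)Oc1ccc([C@H]2Oc3cc(OCc5ccccc5)cc(OCc5ccccc5)c3[C@H](c3c(OCc5ccccc5)cc(OCc5ccccc5)cc3O[C@@H](c9ccc(OCc5ccccc5)cc9)[C@@H](OCc5ccccc5)C=O)[C@H]2OCc5ccccc5)cc1
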